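All runs are calculated with made-up constants, noise included.

The easy step came first: I subtracted neighbouring readings of target in the red run, which is the very flask asked about, to decide whether it needed more reagent or more time.

- red: substrate 2 M; reagent 1.5 equiv; the very flask that is asked about, followed so far
- flask: substrate 2.0 M; reagent 1.50 equiv; time 15 h

red run (percent of the substrate charged)

| time / h | target / % |
|---|---|
| 0.333 | 31.0 |
| 1.00 | 44.6 |
| 2.00 | 50.4 |
| 2.50 | 51.6 |

(each reading ± 0.5 percentage points)

- in percentages every species weighs as the substrate in it: one self-condensation product counts as two
- on the list of suspects stand: 2 substrate -> self-condensation product; reagent + other conformer -> isomer of the product; substrate <-> other conformer; substrate + reagent -> target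
- in a conversion other conformer counts as not yet reacted
- the reaction counts as stopped when no species that holds the substrate changes by six tenths of a point or more over the second half of the time

- at 15 h, what has stopped the reaction, if anything has (other conformer counts as not reacted) (it is still moving / forward and back rates have come level / the reagent has run out first / all of the substrate has reacted)
- the target standing at 15 h, as a percentage of the substrate charged

Target rose 5.8 percentage points between 1.00 h and 2.00 h, then 1.2 points in the next 0.500 h. So its hourly rise fell by a factor of 2.42 across the 0.750 h between the midpoints of those spans. The halving time of the rise, the time in which the hourly rise drops by a factor of 2, came to 0.589 h. This is a rough reading: each reading scatters by 0.5 points, against a last rise of 1.2 points. A rise shrinking at that pace still had 1.5 points to give after 2.50 h, so I reckoned on 53.1 % of target. From there to 15 h lay 21.2 halvings, and a halving time twice as long still left 10.6. Reagent stood at 1.50 equiv, more than the one equivalent the substrate can consume, so I took substrate for the limiting reagent. I decided to add no reagent and not to run this flask past 15 h.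

The forecast gave 54 % of target and "all of the substrate has reacted", holding that “only about 2–3 points of substrate remain to become target”. The flask gave 53.0 % and "all of the substrate has reacted".

    2 substrate → self-condensation product (k = 8.10 × 10⁻⁵ L mol⁻¹ s⁻¹)
    reagent + other conformer → isomer of the product (k = 2.30 × 10⁻⁴ L mol⁻¹ s⁻¹)
    substrate ⇌ other conformer (K = 1.10, k = 3.70 × 10⁻⁴ s⁻¹)
    substrate + reagent → target (k = 1.70 × 10⁻⁴ L mol⁻¹ s⁻¹)

This flask had come to rest: target stood at 53.0 % at 7.50 h and 53.0 % at 15.0 h, with substrate at 0 % and other conformer at 0 %. My 21.2 halvings left 6.2 × 10⁻⁷ points of target still to come in this flask, and ten times the time left its target at 53.0 %. For the flask charged with 0.80 M of substrate at the same equivalents, I assumed that the halving time stretched by the charge ratio, 2.50, to 1.47 h. By my reckoning that made 10.2 halvings and 0.0860 % of the charge unreacted; that flask held 0.0686 % substrate and 0.0722 % other conformer.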